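**Strategy.** The 1,2-dioxane ring is disconnected at C4–C5 (numbering from the lactone carbonyl C1), the bond between the lactone-bearing quaternary carbon and the ring methylene. In the forward sense it is closed as a C4=C5 olefin by ring-closing metathesis of an acyclic dialkyl peroxide that already holds both peroxide-bearing stereocentres: C3 carries an isopropenyl group and the acetic acid arm, C6 a vinyl group, the methyl and the side chain. The step exploits that C4 lies γ to the C1 carboxyl: the new dihydro-1,2-dioxine olefin lets the acid lactonise onto C4 from the face of C3, which fixes the cis ring fusion. C6 comes from a stereospecific epoxide perhydrolysis, C3 from an iminium-catalysed peroxidation.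

Key step: step 10

Remark on numbering: C1 = lactone C=O, C2 = CH2, C3 = CH–O–O, C4 = C(CH3)–O(lactone), C5 = ring CH2, C6 = C(CH3)(side chain)–O–O. The target is (3S,4S,6S) in this numbering.
Remark on materials: 1, 2, 4, 10 and 11 are taken as commercial.

**Step 1**
Reactants: 1 phenylmagnesium bromide; 2 1,11-dibromoundecane
Product: 3 (11-bromoundecyl)benzene
Conditions: 2 (3 equiv), Li2CuCl4 (cat.), THF, 0 °C
Reagents that add atoms: none
Why: Copper-catalysed Grignard–alkyl bromide cross-coupling (Kochi type); the excess of dibromide suppresses double arylation and no stereocentre is involved.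

**Step 2**
Reactants: 3 (11-bromoundecyl)benzene; 4 (S)-2-methylglycidol
Product: 6 (2R)-2-methyl-14-phenyltetradecane-1,2-diol, via Grignard reagent 5 (not isolated)
Conditions: Mg, THF, 40 °C; then 4 (pre-treated with MeMgBr, 1 equiv), CuI (cat.), THF, −30 → 0 °C; aq. NH4Cl
Reagents that add atoms: none
Why: Copper-catalysed SN2 opening of the 2,2-disubstituted epoxide at its unhindered CH2 terminus by the Grignard reagent; the quaternary centre of 4 is not touched and becomes C6 (R in 6 only because the CIP priorities change).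

**Step 3**
Reactants: 6 (2R)-2-methyl-14-phenyltetradecane-1,2-diol
Product: 8 (2R)-2-methyl-2-(12-phenyldodecyl)oxirane, via monotosylate 7 (not isolated)
Conditions: NaH (2.2 equiv), 1-(p-toluenesulfonyl)imidazole, THF, 0 °C → rt
Reagents that add atoms: none
Why: Selective sulfonylation of the primary alkoxide followed by intramolecular Williamson closure (3-exo-tet) by the tertiary alkoxide; the C6–O bond is kept, so the configuration is retained.

**Step 4**
Reactants: 8 (2R)-2-methyl-2-(12-phenyldodecyl)oxirane
Product: 9 (2S)-2-hydroperoxy-2-methyl-14-phenyltetradecan-1-ol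
Conditions: anhydrous H2O2 in Et2O (excess), H3PMo12O40 (phosphomolybdic acid, cat.), rt
Reagents that add atoms: hydrogen peroxide, OO
Why: Acid-catalysed perhydrolysis of a 2,2-disubstituted epoxide, in which H2O2 opens the activated oxirane at the tertiary carbon with inversion (borderline SN2), so that (R)-8 should give the (S)-tertiary hydroperoxide and C6 is set.

**Step 5**
Reactants: 10 methacrolein; 11 (triphenylphosphoranylidene)acetaldehyde
Product: 12 (2E)-4-methylpenta-2,4-dienal
Conditions: 10 (excess), toluene, 80 °C; distillation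
Reagents that add atoms: none
Why: Wittig olefination with a formyl-stabilised ylide, which is (E)-selective; the excess of volatile methacrolein limits a second homologation.

**Step 6**
Reactants: 9 (2S)-2-hydroperoxy-2-methyl-14-phenyltetradecan-1-ol; 12 (2E)-4-methylpenta-2,4-dienal
Product: 13 (3S)-3-{[(2S)-1-hydroxy-2-methyl-14-phenyltetradecan-2-yl]peroxy}-4-methylpent-4-enal
Conditions: (S)-2-[diphenyl(trimethylsilyloxy)methyl]pyrrolidine (20 mol%), PhCO2H (20 mol%), 12 (2 equiv), toluene, −20 °C
Reagents that add atoms: none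
Why: Iminium-catalysed asymmetric conjugate addition of a hydroperoxide to an enal (organocatalytic peroxidation): the α-effect O-nucleophile should add to C3 of the (E)-iminium ion on its Si face, the Re face being shielded by the diaryl(silyloxy)methyl group, which sets 3S, while the acid co-catalyst and low temperature favour protonation and hydrolysis of the β-peroxy enamine over its collapse to an epoxide.

**Step 7**
Reactants: 13 (3S)-3-{[(2S)-1-hydroxy-2-methyl-14-phenyltetradecan-2-yl]peroxy}-4-methylpent-4-enal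
Product: 14 (3S)-3-{[(2S)-1-hydroxy-2-methyl-14-phenyltetradecan-2-yl]peroxy}-4-methylpent-4-enoic acid
Conditions: NaClO2, NaH2PO4, 2-methylbut-2-ene, t-BuOH/H2O, 0 °C
Reagents that add atoms: sodium chlorite, [Na+].[O-]Cl=O
Why: Pinnick oxidation, in which chlorite oxidises only the aldehyde under a mildly acidic buffer that leaves the peroxide, the olefin, the primary alcohol and the β-peroxy stereocentre untouched.

**Step 8**
Reactants: 14 (3S)-3-{[(2S)-1-hydroxy-2-methyl-14-phenyltetradecan-2-yl]peroxy}-4-methylpent-4-enoic acid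
Product: 15 (3S)-4-methyl-3-{[(2S)-2-methyl-1-oxo-14-phenyltetradecan-2-yl]peroxy}pent-4-enoic acid
Conditions: Dess–Martin periodinane, CH2Cl2, 0 °C → rt
Reagents that add atoms: none
Why: Dess–Martin oxidation of the neopentyl primary alcohol; the new α-peroxy aldehyde has no α-hydrogen and so can neither enolise nor undergo Kornblum–DeLaMare fragmentation.

**Step 9**
Reactants: 15 (3S)-4-methyl-3-{[(2S)-2-methyl-1-oxo-14-phenyltetradecan-2-yl]peroxy}pent-4-enoic acid
Product: 16 (3S)-4-methyl-3-{[(3S)-3-methyl-15-phenylpentadec-1-en-3-yl]peroxy}pent-4-enoic acid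
Conditions: 15 pre-treated with KN(SiMe3)2 (1 equiv); Ph3PCH3Br/KN(SiMe3)2 (2 equiv), THF, −78 → 0 °C; dilute HCl work-up
Reagents that add atoms: methyltriphenylphosphonium bromide (as its ylide), C[P+](c1ccccc1)(c1ccccc1)c1ccccc1.[Br-]
Why: Wittig methylenation; C1 is present as its carboxylate, which blocks enolisation and β-elimination of the C3 peroxide, and the non-enolisable aldehyde should react with the ylide faster than the hindered tert/sec dialkyl peroxide.

**Step 10**
Reactants: 16 (3S)-4-methyl-3-{[(3S)-3-methyl-15-phenylpentadec-1-en-3-yl]peroxy}pent-4-enoic acid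
Product: 17 2-[(3S,6S)-4,6-dimethyl-6-(12-phenyldodecyl)-3,6-dihydro-1,2-dioxin-3-yl]acetic acid
Conditions: second-generation Hoveyda–Grubbs catalyst RuCl2(=CH-C6H4-2-OiPr)(H2IMes) (10 mol%), 1,4-benzoquinone (20 mol%), toluene (2 mM), 60 °C, argon purge
Reagents that add atoms: none
Why: Proposed new method: initiation at the monosubstituted vinyl group on C6 should give a ruthenium alkylidene at C5, which engages the isopropenyl olefin on C3 in an intramolecular [2+2] cycloaddition/cycloreversion and expels ethylene, so that the C4–C5 bond appears as the endocyclic trisubstituted olefin of a 3,6-dihydro-1,2-dioxine. The closest known reaction type is ring-closing metathesis of dienyl ethers to 3,6-dihydro-2H-pyrans, together with olefin metathesis in molecules that carry a remote dialkyl peroxide; closing a ring through an O–O tether is the new element. One ring is closed, the six-membered 1,2-dioxine, by metathesis onto the isopropenyl carbon C4 (an endo closure, the C4=C5 olefin ending inside the ring), driven by loss of ethylene. No stereocentre is created: C3 and C6 pass through unchanged, and the olefin is the handle with which step 11 sets C4. The step needs cyclisation over oligomerisation, which high dilution, the gem-disubstitution at C6 and the gauche C–O–O–C geometry should secure. It also needs carbene chemistry over one-electron cleavage of the O–O bond, which is plausible because the divalent ruthenium alkylidene is a poor reductant, the peroxide is a hindered tert/sec dialkyl peroxide, C6 has no allylic hydrogen and benzoquinone suppresses ruthenium hydrides.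

**Step 11**
Reactants: 17 2-[(3S,6S)-4,6-dimethyl-6-(12-phenyldodecyl)-3,6-dihydro-1,2-dioxin-3-yl]acetic acid
Product: 18 (3S,4S,4aR,7aS)-4-iodo-3,4a-dimethyl-3-(12-phenyldodecyl)tetrahydro-3H-furo[3,2-c][1,2]dioxin-6(4H)-one (the 5-iodo derivative of the target, iodine trans to the lactone oxygen)
Conditions: I2, NaHCO3, MeCN/H2O, 0 °C, dark
Reagents that add atoms: iodine, II
Why: Iodolactonisation (5-exo, Markovnikov): the carboxylate tethered to C3 can only open the iodonium ion at the tertiary carbon C4 from its own face, which sets C4 (cis ring fusion, 4S in the target numbering) and places iodine anti on C5.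

**Step 12**
Reactants: 18 (3S,4S,4aR,7aS)-4-iodo-3,4a-dimethyl-3-(12-phenyldodecyl)tetrahydro-3H-furo[3,2-c][1,2]dioxin-6(4H)-one
Product: 19 plakortolide L, (3S,4aS,7aS)-3,4a-dimethyl-3-(12-phenyldodecyl)tetrahydro-3H-furo[3,2-c][1,2]dioxin-6(4H)-one
Conditions: n-Bu3SnH, Et3B/air (cat.), toluene, 0 °C → rt
Reagents that add atoms: none
Why: Radical-chain hydrodeiodination with tin hydride: iodine abstraction is far faster than attack of stannyl radicals on the O–O bond, the ring geometry disfavours attack of the C5 radical on the peroxide, and the temporary C5 stereocentre is removed without touching C3, C4 or C6.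

**Compound list**
1 | phenylmagnesium bromide | Br[Mg]c1ccccc1 | starting material
2 | 1,11-dibromoundecane | BrCCCCCCCCCCCBr | starting material
3 | (11-bromoundecyl)benzene | BrCCCCCCCCCCCc1ccccc1 | intermediate
4 | (S)-2-methylglycidol, [(2S)-2-methyloxiran-2-yl]methanol | C[C@]1(CO)CO1 | starting material
5 | (11-phenylundecyl)magnesium bromide | Br[Mg]CCCCCCCCCCCc1ccccc1 | intermediate (not isolated)
6 | (2R)-2-methyl-14-phenyltetradecane-1,2-diol | C[C@](O)(CO)CCCCCCCCCCCCc1ccccc1 | intermediate
7 | (2R)-2-hydroxy-2-methyl-14-phenyltetradecyl 4-methylbenzenesulfonate | C[C@](O)(COS(=O)(=O)c1ccc(C)cc1)CCCCCCCCCCCCc1ccccc1 | intermediate (not isolated)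
8 | (2R)-2-methyl-2-(12-phenyldodecyl)oxirane | C[C@@]1(CCCCCCCCCCCCc2ccccc2)CO1 | intermediate
9 | (2S)-2-hydroperoxy-2-methyl-14-phenyltetradecan-1-ol | C[C@@](OO)(CO)CCCCCCCCCCCCc1ccccc1 | intermediate
10 | methacrolein | CC(=C)C=O | starting material
11 | (triphenylphosphoranylidene)acetaldehyde | O=CC=P(c1ccccc1)(c1ccccc1)c1ccccc1 | starting material
12 | (2E)-4-methylpenta-2,4-dienal | C=C(C)/C=C/C=O | intermediate
13 | (3S)-3-{[(2S)-1-hydroxy-2-methyl-14-phenyltetradecan-2-yl]peroxy}-4-methylpent-4-enal | C=C(C)[C@H](CC=O)OO[C@](C)(CO)CCCCCCCCCCCCc1ccccc1 | intermediate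
14 | (3S)-3-{[(2S)-1-hydroxy-2-methyl-14-phenyltetradecan-2-yl]peroxy}-4-methylpent-4-enoic acid | C=C(C)[C@H](CC(=O)O)OO[C@](C)(CO)CCCCCCCCCCCCc1ccccc1 | intermediate
15 | (3S)-4-methyl-3-{[(2S)-2-methyl-1-oxo-14-phenyltetradecan-2-yl]peroxy}pent-4-enoic acid | C=C(C)[C@H](CC(=O)O)OO[C@](C)(C=O)CCCCCCCCCCCCc1ccccc1 | intermediate
16 | (3S)-4-methyl-3-{[(3S)-3-methyl-15-phenylpentadec-1-en-3-yl]peroxy}pent-4-enoic acid | C=C(C)[C@H](CC(=O)O)OO[C@](C)(C=C)CCCCCCCCCCCCc1ccccc1 | intermediate
17 | 2-[(3S,6S)-4,6-dimethyl-6-(12-phenyldodecyl)-3,6-dihydro-1,2-dioxin-3-yl]acetic acid | C[C@]1(CCCCCCCCCCCCc2ccccc2)C=C(C)[C@H](CC(=O)O)OO1 | intermediate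
18 | (3S,4S,4aR,7aS)-4-iodo-3,4a-dimethyl-3-(12-phenyldodecyl)tetrahydro-3H-furo[3,2-c][1,2]dioxin-6(4H)-one | C[C@]1(CCCCCCCCCCCCc2ccccc2)[C@@H](I)[C@]2(C)OC(=O)C[C@@H]2OO1 | intermediate
19 | plakortolide L, (3S,4aS,7aS)-3,4a-dimethyl-3-(12-phenyldodecyl)tetrahydro-3H-furo[3,2-c][1,2]dioxin-6(4H)-one | C[C@]1(CCCCCCCCCCCCc2ccccc2)C[C@]2(C)OC(=O)C[C@@H]2OO1 | target

**Step count.** Total: 12 steps. Longest linear sequence: 11 steps (steps 1–4 and 6–12; step 5 is a one-step side branch).

**Steps most likely to fail**

Step 10 (ring-closing metathesis, proposed new method). The ruthenium carbene may cleave the O–O bond by electron transfer, followed by collapse of the allylic peroxide, or it may fail to turn over on two hindered olefins and give oligomers instead. The fallback uses known chemistry and gives up the C–C ring closure: the dioxane is closed through O–C3 by conjugate addition of a C6 peroxide to a butenolide. It sets out from Grignard reagent 5 (made from 3) and returns at 19.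
- Copper-catalysed coupling of 5 with 2,3-dibromopropene gives 2-bromo-14-phenyltetradec-1-ene F1.
- The Grignard reagent of F1 opens (R)-2-methylglycidol, the commercial enantiomer of 4, under CuI catalysis to give (2S)-2-methyl-4-methylidene-16-phenylhexadecane-1,2-diol F2.
- TEMPO/PhI(OAc)2 gives (2S)-2-hydroxy-2-methyl-4-methylidene-16-phenylhexadecanal F3.
- (Triphenylphosphoranylidene)ketene, Ph3P=C=C=O, in hot toluene (O-acylation, then intramolecular Wittig reaction) gives (5S)-5-methyl-5-(2-methylidene-14-phenyltetradecyl)furan-2(5H)-one F4, whose quaternary carbon is C4.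
- Cobalt-catalysed hydroperoxysilylation (Co(acac)2, O2, Et3SiH; Mukaiyama–Isayama) places the peroxide on the tertiary carbon C6 without stereocontrol. It gives (5S)-5-methyl-5-[(2S)-2-methyl-14-phenyl-2-(triethylsilylperoxy)tetradecyl]furan-2(5H)-one F5 and its epimer (5S)-5-methyl-5-[(2R)-2-methyl-14-phenyl-2-(triethylsilylperoxy)tetradecyl]furan-2(5H)-one F6.
- Bu4NF frees the peroxide anions, which add to C3 of the butenolide (6-exo, cis fusion enforced) to give 19 and its C6 epimer (3R,4aS,7aS)-3,4a-dimethyl-3-(12-phenyldodecyl)tetrahydro-3H-furo[3,2-c][1,2]dioxin-6(4H)-one F7.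
- The price is a chromatographic separation at C6.

Step 6 (organocatalytic peroxidation). The β-peroxy enamine may collapse to the 2,3-epoxy aldehyde with loss of the alkoxide (Weitz–Scheffer pathway), the hydroperoxide may add at the diene terminus (1,6-addition), or the facial selectivity may be poor. The fallback forms the C3–O bond by SN2 alkylation of the hydroperoxide instead. It sets out from 9 and returns at 13.
- (3R)-5,5-Dimethoxy-2-methylpent-1-en-3-ol F8 is made by amino-alcohol-catalysed enantioselective addition of (CH2=C(CH3))2Zn to 3,3-dimethoxypropanal.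
- MsCl/Et3N at −20 °C converts it into (3R)-5,5-dimethoxy-2-methylpent-1-en-3-yl methanesulfonate F9.
- The caesium peroxide of 9 (CsOH·H2O, DMF, 0 °C) displaces the mesylate with inversion to give (2S)-2-{[(3S)-5,5-dimethoxy-2-methylpent-1-en-3-yl]peroxy}-2-methyl-14-phenyltetradecan-1-ol F10.
- Mild aqueous acid (Amberlyst-15, acetone/H2O) unmasks the aldehyde and gives 13.

Step 9 (Wittig methylenation). The ylide may attack the O–O bond, or the base may trigger β-elimination of the C3 peroxide on the C1 side (retro-oxa-Michael). The fallback removes every carbonyl β to the peroxide during the olefination. It sets out from 13 and returns at 16.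
- 13 is protected (HC(OMe)3, pyridinium p-toluenesulfonate, MeOH) as the dimethyl acetal F10 (see the fallback for step 6).
- Dess–Martin oxidation gives (2S)-2-{[(3S)-5,5-dimethoxy-2-methylpent-1-en-3-yl]peroxy}-2-methyl-14-phenyltetradecanal F11.
- Methylenation with Ph3P=CH2 gives (3S)-3-{[(3S)-5,5-dimethoxy-2-methylpent-1-en-3-yl]peroxy}-3-methyl-15-phenylpentadec-1-ene F12.
- Aqueous acid gives (3S)-4-methyl-3-{[(3S)-3-methyl-15-phenylpentadec-1-en-3-yl]peroxy}pent-4-enal F13.
- Pinnick oxidation (as in step 7) gives 16.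

**Further compounds**
F1 | step 10 | 2-bromo-14-phenyltetradec-1-ene | C=C(Br)CCCCCCCCCCCCc1ccccc1
F2 | step 10 | (2S)-2-methyl-4-methylidene-16-phenylhexadecane-1,2-diol | C[C@@](O)(CO)CC(=C)CCCCCCCCCCCCc1ccccc1
F3 | step 10 | (2S)-2-hydroxy-2-methyl-4-methylidene-16-phenylhexadecanal | C[C@@](O)(C=O)CC(=C)CCCCCCCCCCCCc1ccccc1
F4 | step 10 | (5S)-5-methyl-5-(2-methylidene-14-phenyltetradecyl)furan-2(5H)-one | C[C@@]1(CC(=C)CCCCCCCCCCCCc2ccccc2)OC(=O)C=C1
F5 | step 10 | (5S)-5-methyl-5-[(2S)-2-methyl-14-phenyl-2-(triethylsilylperoxy)tetradecyl]furan-2(5H)-one | C[C@@]1(C[C@@](C)(OO[Si](CC)(CC)CC)CCCCCCCCCCCCc2ccccc2)OC(=O)C=C1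
F6 | step 10 | (5S)-5-methyl-5-[(2R)-2-methyl-14-phenyl-2-(triethylsilylperoxy)tetradecyl]furan-2(5H)-one | C[C@@]1(C[C@](C)(OO[Si](CC)(CC)CC)CCCCCCCCCCCCc2ccccc2)OC(=O)C=C1
F7 | step 10 | (3R,4aS,7aS)-3,4a-dimethyl-3-(12-phenyldodecyl)tetrahydro-3H-furo[3,2-c][1,2]dioxin-6(4H)-one | C[C@@]1(CCCCCCCCCCCCc2ccccc2)C[C@]2(C)OC(=O)C[C@@H]2OO1
F8 | step 6 | (3R)-5,5-dimethoxy-2-methylpent-1-en-3-ol | C=C(C)[C@H](O)CC(OC)OC
F9 | step 6 | (3R)-5,5-dimethoxy-2-methylpent-1-en-3-yl methanesulfonate | C=C(C)[C@H](OS(C)(=O)=O)CC(OC)OC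
F10 | step 6 | (2S)-2-{[(3S)-5,5-dimethoxy-2-methylpent-1-en-3-yl]peroxy}-2-methyl-14-phenyltetradecan-1-ol | C=C(C)[C@@H](OO[C@](C)(CO)CCCCCCCCCCCCc1ccccc1)CC(OC)OC
F11 | step 9 | (2S)-2-{[(3S)-5,5-dimethoxy-2-methylpent-1-en-3-yl]peroxy}-2-methyl-14-phenyltetradecanal | C=C(C)[C@@H](OO[C@](C)(C=O)CCCCCCCCCCCCc1ccccc1)CC(OC)OC
F12 | step 9 | (3S)-3-{[(3S)-5,5-dimethoxy-2-methylpent-1-en-3-yl]peroxy}-3-methyl-15-phenylpentadec-1-ene | C=C(C)[C@@H](OO[C@](C)(C=C)CCCCCCCCCCCCc1ccccc1)CC(OC)OC
F13 | step 9 | (3S)-4-methyl-3-{[(3S)-3-methyl-15-phenylpentadec-1-en-3-yl]peroxy}pent-4-enal | C=C(C)[C@H](CC=O)OO[C@](C)(C=C)CCCCCCCCCCCCc1ccccc1
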